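## Structural features

The target 21 is a guaiane-type hydroazulene: a cyclopentenone (ring A, C1–C5) fused through C1 and C5 to a cycloheptane (ring B, C5–C10 plus C1), with a tetrasubstituted C4=C5 alkene that carries the C15 methyl and is conjugated to the C3 ketone. Ring B holds all four stereocentres: C1 and C10 are neighbours, C7 and C8 are neighbours, and C8 and C10 are 1,3-related across C9. H1, the C10 methyl, the C8 oxygen and the C7 side chain lie on one face (1R,7S,8R,10S in guaiane numbering). C7 carries the exocyclic carbon C11 as a tertiary acetate with two methyl groups (C12, C13), directly beside the secondary isobutyrate on C8. The fragile points are the tertiary acetate (ionisation, elimination), the two different esters on 1,3-related oxygens (acyl migration), and C1, which is γ to the enone carbonyl and can epimerise through the dienolate. The real difficulty is a seven-membered ring with four stereocentres, whose relative configuration is hard to control on a flexible ring, and the late differentiation of O8 from O11. The key step uses the array C5(=O)–C6H2–C7–C11: with C5 a ketone and C11 an ester it is a γ-keto ester, so C6 can be excised retrosynthetically to leave a cyclohexanone in which the C8 oxygen, the C10 methyl and the C1 substituent are all equatorial on a chair.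

## Logic of the disconnections

21 ⇒ 20 ⇒ 19. The O11–acetyl and then the O8–isobutyryl bonds are cut. Both esters are labile and differ only in the carbinol they sit on, so they are introduced last. This leaves a diol whose hydroxyls differ sharply in steric demand. The forward steps must acylate the secondary O8 selectively, then the tertiary O11 under non-basic conditions so that the O8 acyl group cannot migrate.

19 ⇒ 18. The O8–Si bond is cut. A silyl ether is the only O8 group that survives enolate alkylation, tin radicals, gold catalysis and organometallic addition. The forward step is a buffered fluoride cleavage that leaves the tertiary alcohol and C1 alone.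

18 ⇒ 17 ⇒ 16 ⇒ 15. The C11–C12 and C11–C13 bonds are cut back to an ester carbon, with the C3 carbonyl held at the alcohol level in between. The ester is what makes the key step possible, and the enone would otherwise take up the methyl nucleophile. The forward steps need a clean 1,2-reduction, a non-basic methyl nucleophile (C7–H is α to the ester and β to the silyloxy group) and an oxidant that touches only the allylic alcohol.

15 ⇒ 14. The C4=C5 bond is cut (aldol condensation), opening ring A to a 1,4-diketone. The forward step needs base mild enough not to enolise the ester at C7.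

14 ⇒ 13. The C3=O bond is traced back to the C3≡C4 alkyne. The alkyne is inert to base and radicals and hides the 1,4-dicarbonyl until it is needed. The forward hydration must place oxygen on C3, not C4, which the neighbouring C5 carbonyl secures.

13 ⇒ 12 (key). The C5–C6 bond is cut and C5–C7 re-formed, contracting ring B to a cyclohexanone with a bromomethyl group on C7. Three stereocentres (C1, C8, C10) now sit equatorially on a chair, and C7 no longer needs control, because it passes through a planar radical. The forward step needs one ketone only, low hydrogen-donor concentration, and face-selective hydrogen transfer to C7.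

12 ⇒ 9 + 10 (through 11). The C1–C2 bond is cut. C1 is the only enolisable position of 9, and alkylation next to the C10 methyl gives the trans product. The forward step must avoid β-elimination of the C8 silyloxy group, which the quaternary C7 guarantees.

9 ⇒ 8 ⇒ 7. The O8–Si bond and then the C8–H bond are cut, leading to a meso dione. One desymmetrising reduction then sets C8 and C10 (and the absolute configuration of the whole route). The forward step must choose one of two enantiotopic carbonyls and the axial face, and must not cleave the β,β'-diketo ester.

7 ⇒ 6 ⇒ 5 ⇒ 3 + 4. The two C=O groups are traced to methyl enol ethers and the C6–C7 bond is cut, leading back to an aromatic ester. A Michael–Claisen annulation of a malonate with an enone was rejected, because it places the ester on the ring carbon next to the methyl-bearing carbon and not between the two carbonyls. Direct C-alkylation of a 2-acyl-1,3-dione anion was rejected as well, because such anions alkylate at oxygen. In the Birch product the quaternary carbon is made while C5 and C8 are still enol-ether carbons. The forward step needs C-alkylation of a hindered dienolate by a weak electrophile.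

3 ⇒ 2 ⇒ 1. The C7–C11 bond is cut. The position between two methoxy groups is the most acidic aryl C–H, so lithiation and acylation are regiospecific.

## Other disconnections considered

Alternative 1: The cut undoes the C1–C5 bond and restores a C5–C10 bond, turning the hydroazulenone into the cross-conjugated decalin dienone A1. In the forward sense, irradiation of A1 in acetic acid would give the bicyclic zwitterion, and its solvolytic opening would give A2 with ring A, the C15 methyl, the enone and C1 in place.
- In its favour: the whole 5-7 enone nucleus comes from a decalin made by Robinson annulation, in one step of a very well-established type. For the construction of ring A this is better than the chosen plan, which needs a hydration and an aldol condensation.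
- Against it here: A2 is a trinor skeleton with C6 and C7 as CH2 and C8 only a ketal. C10 becomes a fully substituted acetoxy carbon whose methyl lies on the face opposite to that required relative to H1, so C10 must be deoxygenated and re-set through an alkene. The C7 side chain must then be introduced by enolate chemistry of a C8 ketone, with C7/C9 regiocontrol, and C8 reduced with facial control on a flexible ring.
- Comparison: structurally it leaves C7, C8 and C10 to late substrate control, where the chosen plan sets C1, C8 and C10 on a chair. Mechanistically both key steps are stereoselective rearrangements (equal), but the photoreaction has competing lumiketone-type channels and needs dilute photolysis. In step economy it is judged equal at best, because the repair work after the key step is long.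

Alternative 2: The cut is C7–C8. In the forward sense, SnCl4 would activate the aldehyde of A3, and the γ-carbon of its E-allylsilane (C7) would attack C8, closing ring B to A4 with the C8 hydroxyl and an isopropenyl group on C7.
- In its favour: A4 maps directly onto the target. O8 acylation, Markovnikov hydration of the isopropenyl group (Mukaiyama hydration) and acetylation would finish the synthesis, so the endgame is shorter than in the chosen plan and on this point the alternative is better. It is also tin-free and closed-shell, which is equal or better in practicality.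
- Against it here: a seven-membered ring is closed against an entropic penalty. The 7,8-cis relationship depends on competing synclinal and antiperiplanar transition states in a medium ring and cannot be predicted with confidence. The Lewis acid also binds the enone, and protodesilylation competes. A3 needs a stereodefined trisubstituted allylsilane and C1/C10 set on a cyclopentenone whose C1 is epimerisable.
- Comparison: it sets C7 and C8 in one step but by less predictable control than the hydride and hydrogen-atom deliveries of the chosen plan. Overall step count could be equal or lower if A3 is short to make. The risk is concentrated in the diastereoselectivity of one late step.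

Alternative 3: The cuts are C6–C7 and C9–C10. In the forward sense, Rh2(PTAD)4 (divalent rhodium; ligand enantiomer chosen for the 10S product) would decompose the siloxyvinyl diazoacetate A6, the carbenoid would cyclopropanate the C5=C6 methylene of diene A5, and the cis-divinylcyclopropane would undergo Cope rearrangement to A7.
- In its favour: two C–C bonds and ring B form in one catalytic, enantioselective operation, with C10 set by the catalyst and the stereospecific boat transition state. In bond-forming economy and in its use of catalytic asymmetric induction this is better than the chosen plan.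
- Against it here: A7 lacks the C15 methyl. Its ring-fusion alkene is C1=C5 and not C4=C5, so C1 has to be created later by an isomerisation the key step does not control. C7 and C8 are sp2 and must be set by reduction of the β-keto ester. A5 is an s-cis bis-alkylidene cyclopentane prone to dimerisation, and it offers two alkenes to the carbenoid.
- Comparison: only one of four stereocentres comes from the key step, against three in place and one set in the chosen key step. Both plans must still convert a C7 ester into the C11 carbinol (equal). Total step count is judged similar or higher because of the adjustments after the annulation.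

Key step: step 6

Assumptions and remarks:
- Atom labels C1–C15 are those of the guaiane skeleton of 21 and are kept for every intermediate.
- Step 2 is taken to alkylate C7 anti to the C10 methyl; a syn epimer at C7, if formed, would converge at 13, because C7 becomes a radical centre in step 6.

## Route

Step 1
Reactants: 1 3,5-dimethoxytoluene
Product: 3 methyl 2,6-dimethoxy-4-methylbenzoate, via (2,6-dimethoxy-4-methylphenyl)lithium 2 (not isolated)
Conditions: n-BuLi, THF, 0 → 23 °C; then inverse addition to ClCO2Me, THF, −78 °C
Reagents that add atoms: methyl chloroformate, COC(=O)Cl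
Why: Directed ortho-metalation followed by acylation: the C–H flanked by both methoxy groups is by far the most acidic, and inverse addition to excess chloroformate stops at the ester.

Step 2
Reactants: 3 methyl 2,6-dimethoxy-4-methylbenzoate; 4 dibromomethane
Product: 7 methyl 1-(bromomethyl)-4-methyl-2,6-dioxocyclohexane-1-carboxylate (bromomethyl trans to 4-methyl), via lithium ester dienolate 5 (not isolated), via bis(enol ether) bromide 6 (not isolated)
Conditions: Li, NH3/THF, t-BuOH (1 equiv), −78 °C; isoprene; CH2Br2, −78 → −33 °C; then 1 M HCl, THF, 23 °C
Reagents that add atoms: water, O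
Why: Birch reductive alkylation: two-electron reduction and protonation at the para carbon (C10) give a cross-conjugated ester dienolate, which is C-alkylated at C7 on the face away from the C10 methyl; dilute acid then hydrolyses both methyl enol ethers. The quaternary carbon is thus formed while C5 and C8 are enol-ether carbons, which avoids O-alkylation of a 2-acyl-1,3-dione anion.

Step 3
Reactants: 7 methyl 1-(bromomethyl)-4-methyl-2,6-dioxocyclohexane-1-carboxylate
Product: 8 methyl (1S,2R,4S)-1-(bromomethyl)-2-hydroxy-4-methyl-6-oxocyclohexane-1-carboxylate
Conditions: ketoreductase (NADP+ cat., R-selective at C8), i-PrOH, phosphate buffer pH 6.5, DMSO (5%), 30 °C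
Reagents that add atoms: none
Why: Enzymatic desymmetrising reduction, a known reaction type for 2,2-disubstituted cyclohexane-1,3-diones: 7 is meso, and axial hydride delivery gives the equatorial C8 alcohol cis to the C10 methyl. The enzyme's enantioface preference decides which enantiotopic carbonyl reacts and so fixes C8 and C10 absolutely; near-neutral pH limits hydrolytic ring cleavage.

Step 4
Reactants: 8 methyl (1S,2R,4S)-1-(bromomethyl)-2-hydroxy-4-methyl-6-oxocyclohexane-1-carboxylate
Product: 9 methyl (1S,2R,4S)-1-(bromomethyl)-2-[(tert-butyldimethylsilyl)oxy]-4-methyl-6-oxocyclohexane-1-carboxylate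
Conditions: TBSOTf, 2,6-lutidine, CH2Cl2, −78 → 0 °C
Reagents that add atoms: tert-butyldimethylsilyl trifluoromethanesulfonate, CC(C)(C)[Si](C)(C)OS(=O)(=O)C(F)(F)F
Why: Silyl triflate with a hindered pyridine base silylates the hindered secondary alcohol next to the quaternary carbon without generating an alkoxide, so retro-aldol cleavage of the β-hydroxy ketone is avoided.

Step 5
Reactants: 9 methyl (1S,2R,4S)-1-(bromomethyl)-2-[(tert-butyldimethylsilyl)oxy]-4-methyl-6-oxocyclohexane-1-carboxylate; 10 1-bromobut-2-yne
Product: 12 methyl (1S,3R,4S,6R)-1-(bromomethyl)-3-(but-2-yn-1-yl)-6-[(tert-butyldimethylsilyl)oxy]-4-methyl-2-oxocyclohexane-1-carboxylate, via lithium enolate 11 (not isolated)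
Conditions: LiN(iPr)2, THF, −78 °C; then 10, DMPU, −78 → −30 °C
Reagents that add atoms: none
Why: Kinetic ketone enolate alkylation: C1 is the only enolisable position, and because C7 is quaternary the C8 silyloxy group cannot be eliminated. The propargylic bromide enters anti to the neighbouring C10 methyl, giving the trans arrangement with all three ring substituents equatorial, which is also the thermodynamic one.

Step 6
Reactants: 12 methyl (1S,3R,4S,6R)-1-(bromomethyl)-3-(but-2-yn-1-yl)-6-[(tert-butyldimethylsilyl)oxy]-4-methyl-2-oxocyclohexane-1-carboxylate
Product: 13 methyl (1S,2R,4S,5R)-5-(but-2-yn-1-yl)-2-[(tert-butyldimethylsilyl)oxy]-4-methyl-6-oxocycloheptane-1-carboxylate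
Conditions: Bu3SnH, AIBN (syringe pump), PhH (0.01 M), 80 °C
Reagents that add atoms: none
Why: This is a Dowd–Beckwith ring expansion, the established behaviour of 2-(bromomethyl)-2-alkoxycarbonylcycloalkanones under stannane chain conditions. Bu3Sn• abstracts bromine to give the primary C6 radical, which adds to the C5 carbonyl carbon in a 3-exo-trig closure; the alkoxycyclopropyl radical then opens by β-scission of the old C5–C7 bond, the only cleavage that places the radical on C7 beside the ester. The net change is formation of C5–C6, loss of C5–C7 and enlargement of the cyclohexanone to the cycloheptanone of ring B, so the seven-membered ring arises by exo closure onto C=O followed by fragmentation and not by a direct endo cyclisation. The new stereocentre C7 is set in the final hydrogen transfer: the stannane approaches the planar ester-substituted radical anti to the bulky C8 silyloxy group, which leaves the ester cis to O8 as required. Rearrangement is favoured over direct reduction of the C6 radical by slow addition and high dilution, which keep the stannane concentration low. Regiochemistry is unambiguous because C5 is the only ketone, C8 being a silyl ether already. The butynyl group stays a spectator, since reaching it from C6 would need a bridged 6-exo-dig transition state with the C7 and C1 substituents both axial, which the chair of 12 with equatorial C1, C8 and C10 substituents disfavours. C1, C8 and C10 are not touched.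

Step 7
Reactants: 13 methyl (1S,2R,4S,5R)-5-(but-2-yn-1-yl)-2-[(tert-butyldimethylsilyl)oxy]-4-methyl-6-oxocycloheptane-1-carboxylate
Product: 14 methyl (1S,2R,4S,5R)-2-[(tert-butyldimethylsilyl)oxy]-4-methyl-6-oxo-5-(2-oxobutyl)cycloheptane-1-carboxylate
Conditions: Ph3PAuNTf2 (5 mol%), H2O, 1,4-dioxane, 40 °C
Reagents that add atoms: water, O
Why: Carbonyl-assisted alkyne hydration: cationic monovalent gold activates the alkyne, the C5 carbonyl oxygen adds 5-exo-dig at C3, and water opens the cyclic oxocarbenium. The new carbonyl therefore sits on C3 (a 1,4-diketone) and not on C4.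

Step 8
Reactants: 14 methyl (1S,2R,4S,5R)-2-[(tert-butyldimethylsilyl)oxy]-4-methyl-6-oxo-5-(2-oxobutyl)cycloheptane-1-carboxylate
Product: 15 methyl (5S,6R,8S,8aR)-6-[(tert-butyldimethylsilyl)oxy]-3,8-dimethyl-2-oxo-1,2,4,5,6,7,8,8a-octahydroazulene-5-carboxylate
Conditions: NaOMe, MeOH, 0 → 40 °C
Reagents that add atoms: none
Why: Intramolecular aldol condensation: the C4 enolate of the ethyl ketone adds to C5 to close ring A, and dehydration gives the tetrasubstituted C4=C5 enone; the competing C6-to-C3 aldol could only dehydrate to a bridgehead enone and reverts. Methoxide matches the methyl ester and is far too weak to enolise the ester at C7 at a competitive rate.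

Step 9
Reactants: 15 methyl (5S,6R,8S,8aR)-6-[(tert-butyldimethylsilyl)oxy]-3,8-dimethyl-2-oxo-1,2,4,5,6,7,8,8a-octahydroazulene-5-carboxylate
Product: 16 methyl (5S,6R,8S,8aR)-6-[(tert-butyldimethylsilyl)oxy]-2-hydroxy-3,8-dimethyl-1,2,4,5,6,7,8,8a-octahydroazulene-5-carboxylate (either C3 epimer)
Conditions: NaBH4, CeCl3·7H2O, MeOH, −40 °C
Reagents that add atoms: none
Why: Luche 1,2-reduction masks the enone carbonyl as an allylic alcohol while leaving the ester untouched; the configuration of the new carbinol is irrelevant because it is oxidised again in step 11.

Step 10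
Reactants: 16 methyl (5S,6R,8S,8aR)-6-[(tert-butyldimethylsilyl)oxy]-2-hydroxy-3,8-dimethyl-1,2,4,5,6,7,8,8a-octahydroazulene-5-carboxylate
Product: 17 (5S,6R,8S,8aR)-6-[(tert-butyldimethylsilyl)oxy]-5-(2-hydroxypropan-2-yl)-3,8-dimethyl-1,2,4,5,6,7,8,8a-octahydroazulen-2-ol
Conditions: MeMgBr, CeCl3, THF, −78 → 0 °C; aq. NH4Cl
Reagents that add atoms: methylmagnesium bromide, C[Mg]Br
Why: Double addition of the organocerium reagent to the methyl ester builds the dimethyl carbinol C11 with C12 and C13. The low basicity of the cerium reagent avoids enolisation at C7 and loss of the C8 silyloxy group, and the C3 alkoxide is a spectator.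

Step 11
Reactants: 17 (5S,6R,8S,8aR)-6-[(tert-butyldimethylsilyl)oxy]-5-(2-hydroxypropan-2-yl)-3,8-dimethyl-1,2,4,5,6,7,8,8a-octahydroazulen-2-ol
Product: 18 (5S,6R,8S,8aR)-6-[(tert-butyldimethylsilyl)oxy]-5-(2-hydroxypropan-2-yl)-3,8-dimethyl-4,5,6,7,8,8a-hexahydroazulen-2(1H)-one
Conditions: MnO2, CH2Cl2, 23 °C
Reagents that add atoms: none
Why: Chemoselective allylic oxidation: MnO2 oxidises only the allylic C3 alcohol and restores the enone; the tertiary alcohol and the silyl ether are inert.

Step 12
Reactants: 18 (5S,6R,8S,8aR)-6-[(tert-butyldimethylsilyl)oxy]-5-(2-hydroxypropan-2-yl)-3,8-dimethyl-4,5,6,7,8,8a-hexahydroazulen-2(1H)-one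
Product: 19 (5S,6R,8S,8aR)-6-hydroxy-5-(2-hydroxypropan-2-yl)-3,8-dimethyl-4,5,6,7,8,8a-hexahydroazulen-2(1H)-one
Conditions: HF·pyridine, pyridine, THF, 0 → 23 °C
Reagents that add atoms: none
Why: Fluoride cleavage of the Si–O bond under buffered, weakly acidic conditions, which leaves the tertiary alcohol in place and gives no basic pathway for epimerisation at C1.

Step 13
Reactants: 19 (5S,6R,8S,8aR)-6-hydroxy-5-(2-hydroxypropan-2-yl)-3,8-dimethyl-4,5,6,7,8,8a-hexahydroazulen-2(1H)-one
Product: 20 [(5S,6R,8S,8aR)-5-(2-hydroxypropan-2-yl)-3,8-dimethyl-2-oxo-1,2,4,5,6,7,8,8a-octahydroazulen-6-yl] 2-methylpropanoate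
Conditions: (i-PrCO)2O, DMAP (cat.), pyridine, CH2Cl2, 0 °C
Reagents that add atoms: isobutyric anhydride, CC(C)C(=O)OC(=O)C(C)C
Why: DMAP-catalysed acylation distinguishes the secondary C8 hydroxyl from the tertiary C11 hydroxyl on steric grounds, so only O8 is esterified at low temperature.

Step 14
Reactants: 20 [(5S,6R,8S,8aR)-5-(2-hydroxypropan-2-yl)-3,8-dimethyl-2-oxo-1,2,4,5,6,7,8,8a-octahydroazulen-6-yl] 2-methylpropanoate
Product: 21 [(5S,6R,8S,8aR)-5-(2-acetoxypropan-2-yl)-3,8-dimethyl-2-oxo-1,2,4,5,6,7,8,8a-octahydroazulen-6-yl] 2-methylpropanoate (target)
Conditions: Ac2O, Sc(OTf)3 (cat.), MeCN, −20 °C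
Reagents that add atoms: acetic anhydride, CC(=O)OC(C)=O
Why: Lewis-acid-catalysed acylation esterifies the hindered tertiary alcohol at low temperature. The non-basic medium gives no alkoxide, so the isobutyryl group cannot migrate from O8 to O11 and C1 is not epimerised.

## Compound list

1 | 3,5-dimethoxytoluene (1,3-dimethoxy-5-methylbenzene) | COc1cc(C)cc(OC)c1 | starting material
2 | (2,6-dimethoxy-4-methylphenyl)lithium | COc1cc(C)cc(OC)c1[Li] | intermediate (not isolated)
3 | methyl 2,6-dimethoxy-4-methylbenzoate | COC(=O)c1c(OC)cc(C)cc1OC | intermediate
4 | dibromomethane | BrCBr | starting material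
5 | lithium dienolate of methyl 2,6-dimethoxy-4-methylcyclohexa-2,5-diene-1-carboxylate | COC(O[Li])=C1C(OC)=CC(C)C=C1OC | intermediate (not isolated)
6 | methyl 1-(bromomethyl)-2,6-dimethoxy-4-methylcyclohexa-2,5-diene-1-carboxylate, bromomethyl trans to 4-methyl | COC(=O)[C@@]1(CBr)C(OC)=C[C@@H](C)C=C1OC | intermediate (not isolated)
7 | methyl 1-(bromomethyl)-4-methyl-2,6-dioxocyclohexane-1-carboxylate, meso, bromomethyl trans to 4-methyl | COC(=O)[C@@]1(CBr)C(=O)C[C@@H](C)CC1=O | intermediate
8 | methyl (1S,2R,4S)-1-(bromomethyl)-2-hydroxy-4-methyl-6-oxocyclohexane-1-carboxylate (hydroxyl cis to methyl) | COC(=O)[C@@]1(CBr)C(=O)C[C@@H](C)C[C@H]1O | intermediate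
9 | methyl (1S,2R,4S)-1-(bromomethyl)-2-[(tert-butyldimethylsilyl)oxy]-4-methyl-6-oxocyclohexane-1-carboxylate | COC(=O)[C@@]1(CBr)C(=O)C[C@@H](C)C[C@H]1O[Si](C)(C)C(C)(C)C | intermediate
10 | 1-bromobut-2-yne | CC#CCBr | starting material
11 | lithium enolate of 9 (C1=C5 enolate) | COC(=O)[C@@]1(CBr)C(O[Li])=C[C@@H](C)C[C@H]1O[Si](C)(C)C(C)(C)C | intermediate (not isolated)
12 | methyl (1S,3R,4S,6R)-1-(bromomethyl)-3-(but-2-yn-1-yl)-6-[(tert-butyldimethylsilyl)oxy]-4-methyl-2-oxocyclohexane-1-carboxylate (butynyl trans to methyl, silyloxy cis to methyl, bromomethyl trans to silyloxy) | COC(=O)[C@@]1(CBr)C(=O)[C@H](CC#CC)[C@@H](C)C[C@H]1O[Si](C)(C)C(C)(C)C | intermediate (key-step precursor)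
13 | methyl (1S,2R,4S,5R)-5-(but-2-yn-1-yl)-2-[(tert-butyldimethylsilyl)oxy]-4-methyl-6-oxocycloheptane-1-carboxylate (ester cis to silyloxy) | COC(=O)[C@H]1CC(=O)[C@H](CC#CC)[C@@H](C)C[C@H]1O[Si](C)(C)C(C)(C)C | intermediate (key-step product)
14 | methyl (1S,2R,4S,5R)-2-[(tert-butyldimethylsilyl)oxy]-4-methyl-6-oxo-5-(2-oxobutyl)cycloheptane-1-carboxylate | COC(=O)[C@H]1CC(=O)[C@H](CC(=O)CC)[C@@H](C)C[C@H]1O[Si](C)(C)C(C)(C)C | intermediate
15 | methyl (5S,6R,8S,8aR)-6-[(tert-butyldimethylsilyl)oxy]-3,8-dimethyl-2-oxo-1,2,4,5,6,7,8,8a-octahydroazulene-5-carboxylate (guaiane 1R,7S,8R,10S) | COC(=O)[C@H]1CC2=C(C)C(=O)C[C@@H]2[C@@H](C)C[C@H]1O[Si](C)(C)C(C)(C)C | intermediate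
16 | methyl (5S,6R,8S,8aR)-6-[(tert-butyldimethylsilyl)oxy]-2-hydroxy-3,8-dimethyl-1,2,4,5,6,7,8,8a-octahydroazulene-5-carboxylate, carbinol C3 (guaiane) as either epimer | COC(=O)[C@H]1CC2=C(C)C(O)C[C@@H]2[C@@H](C)C[C@H]1O[Si](C)(C)C(C)(C)C | intermediate
17 | (5S,6R,8S,8aR)-6-[(tert-butyldimethylsilyl)oxy]-5-(2-hydroxypropan-2-yl)-3,8-dimethyl-1,2,4,5,6,7,8,8a-octahydroazulen-2-ol, carbinol C3 (guaiane) as either epimer | CC(C)(O)[C@H]1CC2=C(C)C(O)C[C@@H]2[C@@H](C)C[C@H]1O[Si](C)(C)C(C)(C)C | intermediate
18 | (5S,6R,8S,8aR)-6-[(tert-butyldimethylsilyl)oxy]-5-(2-hydroxypropan-2-yl)-3,8-dimethyl-4,5,6,7,8,8a-hexahydroazulen-2(1H)-one | CC(C)(O)[C@H]1CC2=C(C)C(=O)C[C@@H]2[C@@H](C)C[C@H]1O[Si](C)(C)C(C)(C)C | intermediate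
19 | (5S,6R,8S,8aR)-6-hydroxy-5-(2-hydroxypropan-2-yl)-3,8-dimethyl-4,5,6,7,8,8a-hexahydroazulen-2(1H)-one | CC(C)(O)[C@H]1CC2=C(C)C(=O)C[C@@H]2[C@@H](C)C[C@H]1O | intermediate
20 | [(5S,6R,8S,8aR)-5-(2-hydroxypropan-2-yl)-3,8-dimethyl-2-oxo-1,2,4,5,6,7,8,8a-octahydroazulen-6-yl] 2-methylpropanoate | CC(C)(O)[C@H]1CC2=C(C)C(=O)C[C@@H]2[C@@H](C)C[C@H]1OC(=O)C(C)C | intermediate
21 | [(5S,6R,8S,8aR)-5-(2-acetoxypropan-2-yl)-3,8-dimethyl-2-oxo-1,2,4,5,6,7,8,8a-octahydroazulen-6-yl] 2-methylpropanoate = (1R,7S,8R,10S)-11-acetoxy-3-oxoguai-4-en-8-yl 2-methylpropanoate, CNP0197994.1 | CC(=O)OC(C)(C)[C@H]1CC2=C(C)C(=O)C[C@@H]2[C@@H](C)C[C@H]1OC(=O)C(C)C | target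

## Step count and least certain steps

Total step count: 14. Longest linear sequence: 14 steps (one linear sequence from 1).

**Step 6 (key step).** The most likely failure is hydrogen transfer to the primary C6 radical before it adds to the C5 carbonyl, which would give the unrearranged C7-methyl cyclohexanone. This happens when the stannane concentration is not kept low enough. A second risk is insufficient facial discrimination in the last hydrogen transfer at C7 on the flexible seven-membered ring.
Fallback: the same bond reorganisation is run as a reductive, radical–polar sequence. Starting from 12, SmI2 in THF/HMPA at −78 °C (divalent samarium) reduces the C–Br bond; the carbon nucleophile adds to C5, and the cyclopropanolate fragments to the diiodosamarium ester enolate F1. F1 is protonated from the face anti to the silyloxy group by a bulky phenol and returns to the route at 13. No hydrogen-atom donor is present, so premature reduction cannot occur, and the C7 configuration is set in a separate protonation that can be tuned.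

**Step 2.** The dienolate 5 is flanked by two methoxy-bearing carbons and dibromomethane is a weak electrophile, so incomplete C-alkylation (the enolate is simply protonated on work-up) is the main risk. Loss of a methoxy group or over-reduction of the ester in the dissolving-metal stage is the second.
Fallback: the carboxylate series is used instead. Starting from 2, quenching with CO2 gives 2,6-dimethoxy-4-methylbenzoic acid F2. Its Birch reduction gives a carboxylate dianion, which is more nucleophilic than an ester enolate and cannot be reduced further; alkylation with dibromomethane gives 1-(bromomethyl)-2,6-dimethoxy-4-methylcyclohexa-2,5-diene-1-carboxylic acid F3. Esterification with TMSCHN2 in MeOH/toluene then returns to the route at 6, which is hydrolysed to 7 as before.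

**Step 3.** The β,β'-diketo ester 7 can be cleaved hydrolytically (retro-Claisen ring opening) during long contact with aqueous buffer. An enzyme panel may also fail to combine carbonyl-group choice and axial delivery on this unusual substrate.
Fallback: a chemical desymmetrisation in an aprotic medium. Starting from 7, CBS reduction with (S)-Me-CBS oxazaborolidine and catecholborane in toluene at −78 °C returns directly to 8. The quaternary C7 acts as the large and C9H2 as the small substituent, which predicts the 8R alcohol, and the axial preference of the ring again selects the carbonyl that gives the alcohol cis to the methyl. This fallback makes no new compound (F0).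

**Step 8.** Under alkoxide the ester-bearing C7 could slowly epimerise through the ester enolate, which would also open a path to loss of the C8 silyloxy group. Prolonged base could additionally epimerise C1 once the enone is formed.
Fallback: the ester is converted before any base is used. Starting from 13:
- NaBH4 in MeOH reduces the C5 ketone to the hydroxy ester F4.
- MeMgBr/CeCl3 gives the diol F5.
- Dess–Martin periodinane oxidises only the secondary alcohol, giving the hydroxy ketone F6.
- Ph3PAuNTf2/H2O hydrates the alkyne to the diketone F7.
- NaOMe/MeOH closes ring A.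

The sequence returns to the route at 18 in the same number of steps, and C7 is no longer α to a carbonyl in any basic step.

**Step 14.** Acylation of the hindered tertiary hydroxyl may be slow. Forcing it risks ionisation of the tertiary centre with loss of the oxygen, or scrambling of the two acyl groups between O8 and O11.
Fallback: the order of esterification is reversed. Starting from 18, the tertiary alcohol is acetylated with Ac2O/DMAP/Et3N while O8 is still silylated, giving the silyl ether acetate F8; no neighbouring acyl group can migrate, so forcing is safe. HF·pyridine then gives the hydroxy acetate F9 under acidic conditions, and a rapid acylation with isobutyryl chloride/pyridine at −20 °C returns to the route at 21.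

## Further compounds

F1 | step 6 | diiodosamarium ester enolate of 13 | COC(O[Sm](I)I)=C1CC(=O)[C@H](CC#CC)[C@@H](C)C[C@H]1O[Si](C)(C)C(C)(C)C
F2 | step 2 | 2,6-dimethoxy-4-methylbenzoic acid | COc1cc(C)cc(OC)c1C(O)=O
F3 | step 2 | 1-(bromomethyl)-2,6-dimethoxy-4-methylcyclohexa-2,5-diene-1-carboxylic acid, bromomethyl trans to 4-methyl | OC(=O)[C@@]1(CBr)C(OC)=C[C@@H](C)C=C1OC
F0 | step 3 | none | none
F4 | step 8 | methyl 5-(but-2-yn-1-yl)-2-[(tert-butyldimethylsilyl)oxy]-6-hydroxy-4-methylcycloheptane-1-carboxylate, ring centres as in 13, new carbinol as either epimer | COC(=O)[C@H]1CC(O)[C@H](CC#CC)[C@@H](C)C[C@H]1O[Si](C)(C)C(C)(C)C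
F5 | step 8 | 2-(but-2-yn-1-yl)-5-[(tert-butyldimethylsilyl)oxy]-6-(2-hydroxypropan-2-yl)-3-methylcycloheptan-1-ol, ring centres as in 13, carbinol as either epimer | CC(C)(O)[C@H]1CC(O)[C@H](CC#CC)[C@@H](C)C[C@H]1O[Si](C)(C)C(C)(C)C
F6 | step 8 | 2-(but-2-yn-1-yl)-5-[(tert-butyldimethylsilyl)oxy]-6-(2-hydroxypropan-2-yl)-3-methylcycloheptan-1-one, ring centres as in 13 | CC(C)(O)[C@H]1CC(=O)[C@H](CC#CC)[C@@H](C)C[C@H]1O[Si](C)(C)C(C)(C)C
F7 | step 8 | 5-[(tert-butyldimethylsilyl)oxy]-6-(2-hydroxypropan-2-yl)-3-methyl-2-(2-oxobutyl)cycloheptan-1-one, ring centres as in 13 | CC(C)(O)[C@H]1CC(=O)[C@H](CC(=O)CC)[C@@H](C)C[C@H]1O[Si](C)(C)C(C)(C)C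
F8 | step 14 | 2-[(5S,6R,8S,8aR)-6-[(tert-butyldimethylsilyl)oxy]-3,8-dimethyl-2-oxo-1,2,4,5,6,7,8,8a-octahydroazulen-5-yl]propan-2-yl acetate | CC(=O)OC(C)(C)[C@H]1CC2=C(C)C(=O)C[C@@H]2[C@@H](C)C[C@H]1O[Si](C)(C)C(C)(C)C
F9 | step 14 | 2-[(5S,6R,8S,8aR)-6-hydroxy-3,8-dimethyl-2-oxo-1,2,4,5,6,7,8,8a-octahydroazulen-5-yl]propan-2-yl acetate | CC(=O)OC(C)(C)[C@H]1CC2=C(C)C(=O)C[C@@H]2[C@@H](C)C[C@H]1O
A1 | alternative 1 | (10R)-11,12,13-trinoreudesma-1,4-dien-3-one 8-ethylene ketal (cross-conjugated decalin dienone) | C[C@@]12C=CC(=O)C(C)=C1CCC1(OCCO1)C2
A2 | alternative 1 | 10β-acetoxy-10α-methyl-11,12,13-trinorguai-4-en-3-one 8-ethylene ketal (1β-H) | C1CC2=C(C)C(=O)C[C@@H]2[C@@](C)(OC(C)=O)CC13OCCO3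
A3 | alternative 2 | cyclopentenone aldehyde carrying the (E)-2-methyl-4-(trimethylsilyl)but-2-enyl chain on C5 and the 4-oxobutan-2-yl chain on C1 | C[Si](C)(C)C/C(C)=C/CC1=C(C)C(=O)C[C@@H]1[C@@H](C)CC=O
A4 | alternative 2 | 8-hydroxy-7-isopropenyl hydroazulenone, 7,8-cis, all four centres as in 21 | CC(=C)[C@H]1CC2=C(C)C(=O)C[C@@H]2[C@@H](C)C[C@H]1O
A5 | alternative 3 | (E)-3-ethylidene-4-methylidenecyclopentanone ethylene ketal | C/C=C1\CC2(OCCO2)CC1=C
A6 | alternative 3 | methyl 3-[(tert-butyldimethylsilyl)oxy]-2-diazobut-3-enoate | COC(=O)C(=[N+]=[N-])C(=C)O[Si](C)(C)C(C)(C)C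
A7 | alternative 3 | (10S) bicyclic silyl enol ether β-keto ester with C1=C5 alkene and C3 ethylene ketal, no C15 methyl | COC(=O)C1=C(O[Si](C)(C)C(C)(C)C)C[C@H](C)C2=C(C1)CC3(OCCO3)C2
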